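## Structural features

The target joins an aromadendrane-type carbocycle to a 3,5-diformylphloroglucinol ring. The carbocycle is a cyclopentene (C1–C5) fused along C1–C5 to a seven-membered ring (C1, C5–C10). That ring carries a gem-dimethylcyclopropane on C6–C7 (apex C11) and a tetrasubstituted C1=C10 alkene with a methyl group on C10. The two halves are linked twice: quaternary C4 (methyl) is bonded to the benzylic carbon C7' (isobutyl), and C2 is bonded through an ether oxygen to C2'. The result is a benzo-fused oxepane (O, C2, C3, C4, C7', C1', C2') bridged by C1–C5, an oxabicyclo[4.2.1]nonane core. There are six stereocentres (C2 R, C4 R, C5 R, C6 R, C7 R, C7' S). C4 and C7' are a vicinal quaternary/tertiary pair, C4–C5–C6–C7 are contiguous, and the bridge fixes the relation of the bridgeheads C2 and C4. The fragile points are the C2–O bond (allylic, and attached to a good leaving group once the ring bears two formyl groups), the cyclopropane, the tetrasubstituted alkene and the chelated hydroxy-aldehydes. The real difficulty is the crowded C4/C7' pair and building the 5–7 system onto it with control at C5. The feature the key step uses is that C1 and C6–C10, with the C10 methyl, have the substitution pattern of a toluene ring attached to C2, and that the ring-fusion methine C5 is the one carbon lying between C1 and C6.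

## Logic of the disconnections

**21 ⇒ 20.** The two aryl–formyl bonds (C3'–CHO, C5'–CHO) are cut first. The aldehydes are the most reactive groups and turn the C2–O aryl ether into an allylic ester-like leaving group, so they should arrive last. This leaves an electron-rich resorcinol-type ring. The forward step must formylate twice without acid damage to the allylic ether, alkene and cyclopropane, so it is run on the free diphenol, which is nucleophilic enough for both positions.

**20 ⇒ 19.** The two O–Si bonds are cut. The phenols must be masked through enolate, hydride, Mitsunobu and carbenoid chemistry. Triisopropylsilyl ethers replace the usual methyl ethers so that unmasking needs only fluoride and no Lewis acid next to the allylic ether. The demand is that the aryl silyl ethers survive twelve steps.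

**19 ⇒ 18 ⇒ 17.** C8=C9 is restored and the two cyclopropane bonds C6–C11 and C7–C11 are cut. This removes the C6 and C7 stereocentres and leaves a conjugated triene. The forward steps need site selectivity among three alkenes (terminal C6=C7 over internal C8=C9 and tetrasubstituted C1=C10), attack on the face of the triene anti to C4, and then saturation of the one remaining disubstituted alkene.

**17 ⇒ 14 (key).** C5–C1 and C5–C6 are cut. The cyclopentene, the seven-membered ring and the C5 stereocentre disappear together, leaving an o-tolyl group on C2 of a benzoxepane and a one-carbon carbene precursor on C4. The forward step must direct a non-stabilised carbenoid onto the arene, on its unsubstituted ortho side, faster than C–H insertion or ylide formation. The substrate design helps in three ways: the tolyl group is cis to the carbene carbon, the isobutyl group is trans to it, and the oxygens near the carbenoid carry bulky silyl groups, not methyl groups.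

**14 ⇒ 13 ⇒ 12.** The C=N group is exchanged back and the O–C2 bond is cut. The seven-membered ether closes by SN2 at benzylic C2, which opens the ring to a phenol and a secondary alcohol. Because the closure inverts C2, 12 must be (S) at C2. C5 must be masked by a group with no acidic N–H, so that only the phenol acts as the Mitsunobu nucleophile.

**12 ⇒ 10 ⇒ 8.** C5 is returned to the carboxyl level and the C2–H bond is cut (alcohol back to ketone). The phenol oxygen and C5 are then tied up as a lactone and the C2 stereocentre is gone. The forward reduction must be reagent-controlled, because quaternary C4 is too remote to direct it.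

**8 ⇒ 7.** The C2=O bond is traced to a C2=CH2 bond. An aryl ketone is more acidic than the lactone and could not be carried through the enolate steps; a 1,1-disubstituted styrene can.

**7 ⇒ 6 ⇒ 3 + 5 (5 ⇒ 4).** C4–CH3 is cut first, then C4–C3. The dihydrocoumarin ring is a rigid template in which C7' directs both alkylations to the opposite face. Introducing methyl last therefore places it trans to isobutyl, which is the C4/C7' relation of the target. The demand is high trans selectivity in forming a quaternary centre, which is why the smallest electrophile is kept for that step.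

**3 ⇒ 2 ⇒ 1.** The C7'–isobutyl bond and the O–Si bonds are cut, leading to a flat, achiral coumarin. The forward conjugate addition must be catalyst-controlled, since C7' is the centre from which C4 (and through it C5, C6 and C7) is derived.

## Other disconnections considered

**Alternative 1:** The cut is the C3–C4 bond, traced back to a cyclohexene oxide. In the forward step a Lewis acid (for example BF3·OEt2) would open the trisubstituted epoxide A1 at tertiary C4, and ring carbon C3 would shift from C7' to C4. This contracts the six-membered ring and releases C7' as the formyl group of cyclopentane A2.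
- In its favour: the semipinacol-type rearrangement of 1-methylcyclohexene oxides to 1-methylcyclopentanecarbaldehydes is well documented. It sets quaternary C4 stereospecifically from the epoxide face, and the cyclopropane-bearing seven-membered ring could come from the chiral pool, so no late cyclopropanation is needed.
- Against it here: A2 solves only C4. The aryl group must then be added to a neopentyl aldehyde, the isobutyl group introduced at C7' with control next to the quaternary centre, and the oxepane oxygen bond and the C1=C10 alkene made afterwards. A hydride shift to a ketone and Lewis-acid opening of the cyclopropane are competing paths.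
- Comparison: on precedent the alternative is better than the chosen key step, and on early, purely carbocyclic construction of C4 it is at least equal. It is weaker on step economy and leaves the C4/C7' relation open, which the chosen plan settles with a lactone template.

**Alternative 2:** The cut is the C2'–O bond. In the forward step the C2 alkoxide of fluoroarene A3 (KN(SiMe3)2 or Cs2CO3) would displace fluoride, which is activated by ortho and para formyl groups, to give the target dimethyl ether A4.
- In its favour: the substitution is convergent and runs with retention at C2, and the aldehydes are already in place, so no late formylation is needed. On that last point it is better than the chosen plan.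
- Against it here: A3 already contains the complete carbocycle and the C4–C7' bond to a hexasubstituted arene, so the hardest bond must be made earlier between two crowded fragments. An alkoxide next to two aldehydes invites hemiacetal and hydride-transfer chemistry. A4 still needs cleavage of two methyl ethers beside an allylic aryl ether that the formyl groups have activated.
- Comparison: the ring-closing mechanism is more reliable than a new carbenoid reaction, and the end game is equal in length. The chosen plan avoids the final demethylation and builds the C4/C7' pair before the carbocycle exists.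

**Alternative 3:** The cut is the C1–C2 bond. In the forward step Rh2(OAc)4 or Rh2(O2CCPh3)4 would decompose the cyclic diazoketone A5, and the carbenoid at C1 would insert into a C2–H bond next to the ether oxygen to give the bridged ketone A6.
- In its favour: insertion of an acceptor carbenoid into an oxygen-activated C–H bond with five-membered ring closure has much better precedent than the chosen key step. The cyclopropane would come ready-made, so steps 12 and 13 of the chosen route would not be needed.
- Against it here: A5 requires a bond between quaternary C4 and a ring carbon of the seven-membered ketone, with three contiguous stereocentres. The insertion must choose one of two diastereotopic C2–H bonds and compete with ylide formation at the adjacent oxygen and attack on the electron-rich arene. A6 must still be converted at C10 into the methyl-bearing tetrasubstituted alkene without migration of the double bond.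
- Comparison: it is better on mechanism and precedent and equal on ring count per step (one ring, one bond, against two rings and two bonds here). It is weaker on the supply of its precursor and on the later alkene installation.

Key step: step 11

Remarks on the chemistry, made before the steps:
- The locants follow the terpenoid numbering used above (C1–C11, C1'–C7'). In systematic benzoxepine and chromanone names, C7' is ring position 5 and 4 respectively.
- The substrate 14 and product 17 of the key step were checked atom by atom against the target: 14 carries C2 (R), C4 (R), C7' (S) and 17 adds C5 (R). No correction of connectivity or configuration was needed. The changes made are in the spectator groups (silyl ethers in place of methyl ethers) and in the way 14 is reached.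
- 5,7-Dihydroxycoumarin and 2-isopropenyltoluene are taken as catalogue compounds.
- In step 2 the ligand enantiomer is the one that gives (S)-3; the sense is checked in the first run.
- CIP descriptors at C7' change between intermediates only because neighbour priorities change; the geometry is constant.

## Route

Step 1
Reactants: 1 5,7-dihydroxy-2H-chromen-2-one (5,7-dihydroxycoumarin)
Product: 2 5,7-bis(triisopropylsilyloxy)-2H-chromen-2-one
Conditions: TIPSCl, imidazole, DMF, rt
Reagents that add atoms: triisopropylsilyl chloride, CC(C)[Si](Cl)(C(C)C)C(C)C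
Why: Silyl ether formation on both phenols; the bulky, fluoride-labile groups are chosen so that the later carbenoid finds no nucleophilic methoxy oxygen and the final unmasking needs no Lewis acid.

Step 2
Reactants: 2 5,7-bis(triisopropylsilyloxy)-2H-chromen-2-one
Product: 3 (4S)-4-isobutyl-5,7-bis(triisopropylsilyloxy)chroman-2-one
Conditions: CuBr·SMe2 (5 mol %), 1-[2-(diphenylphosphino)ferrocenyl]ethyldicyclohexylphosphine (Josiphos, 6 mol %, enantiomer as required for (S)-3), i-BuMgBr, t-BuOMe, –72 °C; aq. NH4Cl
Reagents that add atoms: isobutylmagnesium bromide, CC(C)C[Mg]Br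
Why: Copper-catalysed asymmetric conjugate addition of a Grignard reagent to a coumarin; the chiral ferrocenyl bisphosphine–copper complex selects one face of the C3=C4 bond and sets C7' as (S), and slow addition at low temperature keeps 1,2-addition to the aryl ester down.

Step 3
Reactants: 4 1-methyl-2-(prop-1-en-2-yl)benzene (2-isopropenyltoluene)
Product: 5 1-(3-bromoprop-1-en-2-yl)-2-methylbenzene
Conditions: NBS, TsOH·H2O (10 mol %), THF, reflux
Reagents that add atoms: N-bromosuccinimide, O=C1CCC(=O)N1Br
Why: Allylic bromination of an α-methylstyrene through the ionic bromonium/elimination pathway, which leaves the aryl methyl group untouched.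

Step 4
Reactants: 3 (4S)-4-isobutyl-5,7-bis(triisopropylsilyloxy)chroman-2-one, 5 1-(3-bromoprop-1-en-2-yl)-2-methylbenzene
Product: 6 (3S,4S)-4-isobutyl-3-[2-(2-methylphenyl)prop-2-enyl]-5,7-bis(triisopropylsilyloxy)chroman-2-one (3,4-trans)
Conditions: LiN(SiMe3)2, THF, –78 °C; then 5, –78 to –40 °C
Reagents that add atoms: none
Why: Lactone enolate alkylation with an allylic bromide; the isobutyl group, held pseudo-axial by the peri silyloxy group, shields one face, so the electrophile enters trans (this C3 centre is erased in step 5).

Step 5
Reactants: 6 (3S,4S)-4-isobutyl-3-[2-(2-methylphenyl)prop-2-enyl]-5,7-bis(triisopropylsilyloxy)chroman-2-one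
Product: 7 (3R,4R)-4-isobutyl-3-methyl-3-[2-(2-methylphenyl)prop-2-enyl]-5,7-bis(triisopropylsilyloxy)chroman-2-one (methyl trans to isobutyl)
Conditions: LiN(SiMe3)2, THF, –78 °C; MeI, DMPU, –78 to –30 °C
Reagents that add atoms: iodomethane, CI
Why: Second enolate alkylation; MeI attacks the fully substituted enolate anti to the pseudo-axial isobutyl group, so methyl ends trans to isobutyl and the arylallyl chain cis, which fixes quaternary C4 relative to C7' as in the target.

Step 6
Reactants: 7 (3R,4R)-4-isobutyl-3-methyl-3-[2-(2-methylphenyl)prop-2-enyl]-5,7-bis(triisopropylsilyloxy)chroman-2-one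
Product: 8 (3R,4R)-4-isobutyl-3-methyl-3-[2-(2-methylphenyl)-2-oxoethyl]-5,7-bis(triisopropylsilyloxy)chroman-2-one
Conditions: O3, CH2Cl2, –78 °C (to first excess); Me2S, –78 °C to rt
Reagents that add atoms: ozone, [O-][O+]=O
Why: Ozonolysis with reductive work-up; the 1,1-disubstituted styrene reacts far faster than the silyloxy arene at –78 °C, and the aryl ketone appears only after all enolate chemistry is finished.

Step 7
Reactants: 8 (3R,4R)-4-isobutyl-3-methyl-3-[2-(2-methylphenyl)-2-oxoethyl]-5,7-bis(triisopropylsilyloxy)chroman-2-one
Product: 10 (3R,5S)-3-{(1R)-1-[2-hydroxy-4,6-bis(triisopropylsilyloxy)phenyl]-3-methylbutyl}-3-methyl-5-(2-methylphenyl)oxolan-2-one, via hydroxy dihydrocoumarin 9 (not isolated)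
Conditions: (R)-1-methyl-3,3-diphenyltetrahydro-1H,3H-pyrrolo[1,2-c][1,3,2]oxazaborole (20 mol %), BH3·SMe2, THF, –20 °C; MeOH; then Et3N (cat.), CH2Cl2, rt
Reagents that add atoms: none
Why: CBS reduction with reagent control: with aryl as the large group the (R)-oxazaborolidine gives the (S)-carbinol at C2. The new hydroxyl then takes the acyl group from the phenol oxygen (translactonisation to the more stable γ-lactone, retention at C2), which frees the phenol.

Step 8
Reactants: 10 (3R,5S)-3-{(1R)-1-[2-hydroxy-4,6-bis(triisopropylsilyloxy)phenyl]-3-methylbutyl}-3-methyl-5-(2-methylphenyl)oxolan-2-one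
Product: 12 (E)-(2R,4S)-4-hydroxy-2-{(1S)-1-[2-hydroxy-4,6-bis(triisopropylsilyloxy)phenyl]-3-methylbutyl}-2-methyl-4-(2-methylphenyl)butanal N,N-dimethylhydrazone, via lactol 11 (not isolated)
Conditions: i-Bu2AlH (2.5 equiv), CH2Cl2, –78 °C; aq. potassium sodium tartrate; crude lactol, Me2NNH2, AcOH (cat.), EtOH, 60 °C
Reagents that add atoms: 1,1-dimethylhydrazine, CN(C)N
Why: Half-reduction of the γ-lactone to the lactol, then condensation of its open hydroxy-aldehyde form with the hydrazine. The dimethylhydrazone masks C5 without an acidic N–H, so the phenol and the C2 hydroxyl are the only partners in the next step.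

Step 9
Reactants: 12 (E)-(2R,4S)-4-hydroxy-2-{(1S)-1-[2-hydroxy-4,6-bis(triisopropylsilyloxy)phenyl]-3-methylbutyl}-2-methyl-4-(2-methylphenyl)butanal N,N-dimethylhydrazone
Product: 13 (2R,4R,5S)-5-isobutyl-4-methyl-2-(2-methylphenyl)-6,8-bis(triisopropylsilyloxy)-2,3,4,5-tetrahydro-1-benzoxepine-4-carbaldehyde N,N-dimethylhydrazone
Conditions: PPh3, DIAD, toluene (0.01 M), 0 °C to rt
Reagents that add atoms: none
Why: Intramolecular Mitsunobu etherification; the phenol displaces the activated benzylic oxygen with inversion (C2 S to R), which places the tolyl group cis to the hydrazone carbon. Quaternary C4 and high dilution favour the seven-membered ring closure over elimination.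

Step 10
Reactants: 13 (2R,4R,5S)-5-isobutyl-4-methyl-2-(2-methylphenyl)-6,8-bis(triisopropylsilyloxy)-2,3,4,5-tetrahydro-1-benzoxepine-4-carbaldehyde N,N-dimethylhydrazone
Product: 14 (2R,4R,5S)-5-isobutyl-4-methyl-2-(2-methylphenyl)-6,8-bis(triisopropylsilyloxy)-2,3,4,5-tetrahydro-1-benzoxepine-4-carbaldehyde N-tosylhydrazone
Conditions: TsNHNH2 (3 equiv), AcOH, MeOH/THF, 50 °C
Reagents that add atoms: 4-methylbenzenesulfonohydrazide, Cc1ccc(cc1)S(=O)(=O)NN
Why: Acid-catalysed hydrazone exchange (transimination); protonation at the dimethylamino nitrogen activates the C=N bond for addition of the sulfonyl hydrazide and 1,1-dimethylhydrazine leaves. No stereocentre is involved.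

Step 11
Reactants: 14 (2R,4R,5S)-5-isobutyl-4-methyl-2-(2-methylphenyl)-6,8-bis(triisopropylsilyloxy)-2,3,4,5-tetrahydro-1-benzoxepine-4-carbaldehyde N-tosylhydrazone
Product: 17 bridged cycloheptatriene (2R,4R,5R,7'S; double bonds C1=C10/C8=C9/C6=C7; H5 endo; aryl bis-silyl ether), via diazoalkane 15 (not isolated), via norcaradiene 16 (not isolated)
Conditions: NaH, THF, 0 °C to rt; then Rh2(O2CCF3)4 (2 mol %), BnEt3NCl (10 mol %), ClCH2CH2Cl, 70 °C
Reagents that add atoms: none
Why: Proposed new method: deprotonation of 14 and warming expel sulfinate (Bamford–Stevens) to give diazoalkane 15, which Rh2(O2CCF3)4 turns into an electrophilic, non-stabilised carbenoid at C5; since C4 is quaternary no 1,2-hydride shift can intercept it, and it adds across the ipso–ortho bond of the cis-disposed o-tolyl group to give norcaradiene 16, whose disrotatory 6π electrocyclic opening breaks C1–C6 and gives 17 — the closest known reaction types are the dirhodium-catalysed intramolecular Buchner reaction of diazoketones with tethered arenes and the copper-halide-catalysed ring expansion of benzene by diazomethane, here extended to an alkyl carbenoid made in situ from a tosylhydrazone. The cyclopentene closes by formation of C5–C1 through the three-atom tether C4–C3–C2 as the first bond of an intramolecular [2+1] cycloaddition onto the ipso carbon, and the seven-membered ring arises by one-carbon expansion of the arene once C5–C6 is formed and the norcaradiene opens. The only new stereocentre, C5, is fixed by C4 and the bridged frame: the cyclopropane can form only with C6 on the exo face of the emerging cyclopentane, away from the four-atom O–aryl–C7' bridge, which leaves H5 pointing towards that bridge as in the target. Arene addition must outrun 1,5-insertion into the isobutyl methine C–H; this is addressed by the perfluorocarboxylate ligands, which favour aromatic cycloaddition over aliphatic insertion, and by the peri silyloxy group at C6', which holds the isobutyl chain on the face of the oxepane opposite to C5. Attack at the unsubstituted ortho carbon follows from the steric cost of cyclopropanating the methyl-bearing position, so the tolyl methyl ends on C10 of the tetrasubstituted alkene. The silyl ethers also remove the nucleophilic alkoxy oxygen that would otherwise lie within reach of the carbenoid.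

Step 12
Reactants: 17 bridged cycloheptatriene (2R,4R,5R,7'S)
Product: 18 gem-dimethylcyclopropane diene (2R,4R,5R,6R,7R,7'S; cyclopropane C6–C7–C11; double bonds C1=C10/C8=C9)
Conditions: CoBr2 complex of 2,6-bis[1-(2-tert-butylphenylimino)ethyl]pyridine (10 mol %), Zn, ZnBr2, Me2CCl2, THF, rt
Reagents that add atoms: 2,2-dichloropropane, CC(C)(Cl)Cl
Why: Cobalt-catalysed reductive dimethylcyclopropanation of a conjugated diene unit; the cobalt carbenoid transfers isopropylidene to the least substituted terminal alkene C6=C7, not to internal C8=C9 or tetrasubstituted C1=C10. Addition on the convex face, anti to quaternary C4 and its methyl group, sets C6 and C7 (both R) with the cyclopropane cis to H5.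

Step 13
Reactants: 18 gem-dimethylcyclopropane diene (2R,4R,5R,6R,7R,7'S)
Product: 19 bis-silyl ether of the deformyl target (2R,4R,5R,6R,7R,7'S; only C1=C10 unsaturated)
Conditions: 2-nitrobenzenesulfonyl hydrazide, Et3N, CH2Cl2, rt
Reagents that add atoms: none
Why: Diimide reduction by concerted syn transfer of two hydrogens; the cis-disubstituted C8=C9 alkene is reduced, while the tetrasubstituted C1=C10 alkene, the cyclopropane and the allylic C2–O bond do not react with diimide.

Step 14
Reactants: 19 bis-silyl ether of the deformyl target
Product: 20 deformyl target diphenol (2R,4R,5R,6R,7R,7'S; free 4'- and 6'-OH)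
Conditions: Bu4NF, AcOH, THF, 0 °C
Reagents that add atoms: none
Why: Fluoride cleavage of both aryl silyl ethers; the acetic acid buffer protects the electron-rich diphenol from oxidation, and no acid or Lewis acid strong enough to ionise the allylic ether is present.

Step 15
Reactants: 20 deformyl target diphenol
Product: 21 CNP0388405.1 (target; 3',5'-diformyl-4',6'-dihydroxy; 2R,4R,5R,6R,7R,7'S)
Conditions: POCl3, DMF, MeCN, 0 °C to rt; then H2O, 40 °C
Reagents that add atoms: N,N-dimethylformamide, CN(C)C=O; water, O
Why: Vilsmeier–Haack formylation; the free phloroglucinol-type ring is nucleophilic enough to take the chloroiminium electrophile at both open positions C3' and C5' (each ortho or para to three oxygens), and hydrolysis gives the two hydrogen-bonded aldehydes.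

## Compound list

1 | 5,7-dihydroxy-2H-chromen-2-one | O=C1C=Cc2c(O)cc(O)cc2O1 | starting material
2 | 5,7-bis(triisopropylsilyloxy)-2H-chromen-2-one | O=C1C=Cc2c(O[Si](C(C)C)(C(C)C)C(C)C)cc(O[Si](C(C)C)(C(C)C)C(C)C)cc2O1 | intermediate
3 | (4S)-4-isobutyl-5,7-bis(triisopropylsilyloxy)chroman-2-one | O=C1C[C@H](CC(C)C)c2c(O[Si](C(C)C)(C(C)C)C(C)C)cc(O[Si](C(C)C)(C(C)C)C(C)C)cc2O1 | intermediate
4 | 1-methyl-2-(prop-1-en-2-yl)benzene | CC(=C)c1ccccc1C | starting material
5 | 1-(3-bromoprop-1-en-2-yl)-2-methylbenzene | BrCC(=C)c1ccccc1C | intermediate
6 | (3S,4S)-4-isobutyl-3-[2-(2-methylphenyl)prop-2-enyl]-5,7-bis(triisopropylsilyloxy)chroman-2-one, 3,4-trans | O=C1[C@@H](CC(=C)c2ccccc2C)[C@H](CC(C)C)c2c(O[Si](C(C)C)(C(C)C)C(C)C)cc(O[Si](C(C)C)(C(C)C)C(C)C)cc2O1 | intermediate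
7 | (3R,4R)-4-isobutyl-3-methyl-3-[2-(2-methylphenyl)prop-2-enyl]-5,7-bis(triisopropylsilyloxy)chroman-2-one, methyl trans to isobutyl | O=C1[C@](C)(CC(=C)c2ccccc2C)[C@H](CC(C)C)c2c(O[Si](C(C)C)(C(C)C)C(C)C)cc(O[Si](C(C)C)(C(C)C)C(C)C)cc2O1 | intermediate
8 | (3R,4R)-4-isobutyl-3-methyl-3-[2-(2-methylphenyl)-2-oxoethyl]-5,7-bis(triisopropylsilyloxy)chroman-2-one | O=C1[C@](C)(CC(=O)c2ccccc2C)[C@H](CC(C)C)c2c(O[Si](C(C)C)(C(C)C)C(C)C)cc(O[Si](C(C)C)(C(C)C)C(C)C)cc2O1 | intermediate
9 | (3R,4R)-3-[(2S)-2-hydroxy-2-(2-methylphenyl)ethyl]-4-isobutyl-3-methyl-5,7-bis(triisopropylsilyloxy)chroman-2-one | O=C1[C@](C)(C[C@H](O)c2ccccc2C)[C@H](CC(C)C)c2c(O[Si](C(C)C)(C(C)C)C(C)C)cc(O[Si](C(C)C)(C(C)C)C(C)C)cc2O1 | intermediate (not isolated)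
10 | (3R,5S)-3-{(1R)-1-[2-hydroxy-4,6-bis(triisopropylsilyloxy)phenyl]-3-methylbutyl}-3-methyl-5-(2-methylphenyl)oxolan-2-one | O=C1O[C@H](c2ccccc2C)C[C@]1(C)[C@H](CC(C)C)c1c(O[Si](C(C)C)(C(C)C)C(C)C)cc(O[Si](C(C)C)(C(C)C)C(C)C)cc1O | intermediate
11 | lactol of 10: (3R,5S)-3-{(1R)-1-[2-hydroxy-4,6-bis(triisopropylsilyloxy)phenyl]-3-methylbutyl}-3-methyl-5-(2-methylphenyl)oxolan-2-ol, both anomers | OC1O[C@H](c2ccccc2C)C[C@]1(C)[C@H](CC(C)C)c1c(O[Si](C(C)C)(C(C)C)C(C)C)cc(O[Si](C(C)C)(C(C)C)C(C)C)cc1O | intermediate (not isolated)
12 | (E)-(2R,4S)-4-hydroxy-2-{(1S)-1-[2-hydroxy-4,6-bis(triisopropylsilyloxy)phenyl]-3-methylbutyl}-2-methyl-4-(2-methylphenyl)butanal N,N-dimethylhydrazone | CN(C)/N=C/[C@](C)(C[C@H](O)c1ccccc1C)[C@H](CC(C)C)c1c(O[Si](C(C)C)(C(C)C)C(C)C)cc(O[Si](C(C)C)(C(C)C)C(C)C)cc1O | intermediate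
13 | (2R,4R,5S)-5-isobutyl-4-methyl-2-(2-methylphenyl)-6,8-bis(triisopropylsilyloxy)-2,3,4,5-tetrahydro-1-benzoxepine-4-carbaldehyde N,N-dimethylhydrazone (E) | Cc1ccccc1[C@H]1C[C@@](C)(/C=N/N(C)C)[C@H](CC(C)C)c2c(O[Si](C(C)C)(C(C)C)C(C)C)cc(O[Si](C(C)C)(C(C)C)C(C)C)cc2O1 | intermediate
14 | (2R,4R,5S)-5-isobutyl-4-methyl-2-(2-methylphenyl)-6,8-bis(triisopropylsilyloxy)-2,3,4,5-tetrahydro-1-benzoxepine-4-carbaldehyde N-tosylhydrazone (E); substrate of the key step | Cc1ccccc1[C@H]1C[C@@](C)(/C=N/NS(=O)(=O)c2ccc(C)cc2)[C@H](CC(C)C)c2c(O[Si](C(C)C)(C(C)C)C(C)C)cc(O[Si](C(C)C)(C(C)C)C(C)C)cc2O1 | intermediate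
15 | (2R,4R,5S)-4-(diazomethyl)-5-isobutyl-4-methyl-2-(2-methylphenyl)-6,8-bis(triisopropylsilyloxy)-2,3,4,5-tetrahydro-1-benzoxepine | Cc1ccccc1[C@H]1C[C@@](C)(C=[N+]=[N-])[C@H](CC(C)C)c2c(O[Si](C(C)C)(C(C)C)C(C)C)cc(O[Si](C(C)C)(C(C)C)C(C)C)cc2O1 | intermediate (not isolated)
16 | norcaradiene: cyclopropane C5–C1–C6 on the exo face of the new cyclopentane (syn to the C4 methyl), cyclohexadiene C7=C8/C9=C10 with methyl on C10, benzoxepane unchanged | CC1=CC=C[C@H]2[C@H]3[C@@]12[C@H]1C[C@]3(C)[C@H](CC(C)C)c2c(O[Si](C(C)C)(C(C)C)C(C)C)cc(O[Si](C(C)C)(C(C)C)C(C)C)cc2O1 | intermediate (not isolated)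
17 | bridged cycloheptatriene, (2R,4R,5R,7'S): cyclopentene C1–C5 fused to cyclohepta-triene (C1=C10, C8=C9, C6=C7; methyl on C10), C4 methyl, C4–C7' and C2–O–C2' links to the 4',6'-bis(triisopropylsilyloxy)phenyl ring, isobutyl on C7', H5 endo; product of the key step | CC1=C2[C@H](C=CC=C1)[C@]1(C)C[C@H]2Oc2cc(O[Si](C(C)C)(C(C)C)C(C)C)cc(O[Si](C(C)C)(C(C)C)C(C)C)c2[C@H]1CC(C)C | intermediate
18 | as 17 with a gem-dimethylcyclopropane on C6–C7 (cis to H5), (2R,4R,5R,6R,7R,7'S); C1=C10 and C8=C9 remain | CC1=C2[C@H]([C@H]3[C@@H](C=C1)C3(C)C)[C@]1(C)C[C@H]2Oc2cc(O[Si](C(C)C)(C(C)C)C(C)C)cc(O[Si](C(C)C)(C(C)C)C(C)C)c2[C@H]1CC(C)C | intermediate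
19 | as 18 with C8–C9 saturated (only C1=C10 left), (2R,4R,5R,6R,7R,7'S); 4',6'-bis-silyl ether of the deformyl target | CC1=C2[C@H]([C@H]3[C@@H](CC1)C3(C)C)[C@]1(C)C[C@H]2Oc2cc(O[Si](C(C)C)(C(C)C)C(C)C)cc(O[Si](C(C)C)(C(C)C)C(C)C)c2[C@H]1CC(C)C | intermediate
20 | deformyl target: 4',6'-diphenol, (2R,4R,5R,6R,7R,7'S) | CC1=C2[C@H]([C@H]3[C@@H](CC1)C3(C)C)[C@]1(C)C[C@H]2Oc2cc(O)cc(O)c2[C@H]1CC(C)C | intermediate
21 | CNP0388405.1, (2R,4R,5R,6R,7R,7'S) | CC1=C2[C@H]([C@H]3[C@@H](CC1)C3(C)C)[C@]1(C)C[C@H]2Oc2c(C=O)c(O)c(C=O)c(O)c2[C@H]1CC(C)C | target

## Step count and least certain steps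

Total: 15 steps. Longest linear sequence: 14 steps (1 to 21 through steps 1, 2 and 4–15); step 3 is a one-step side branch.

**Step 11 (key step, no direct precedent).** The carbenoid may be diverted before it reaches the arene:
- 1,5-insertion into the tertiary C–H of the isobutyl group;
- capture by the ring ether oxygen, followed by shift or elimination of the ylide;
- 1,2-shift of a C4 substituent;
- addition on the methyl-bearing ortho side;
- slow isomerisation of the triene at 70 °C.

Alkyl carbenoids without a stabilising group are short-lived and unselective, and the salt-based generation needs heat.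

Fallback, from 13 back to 17: exchange of 13 with hydrazine hydrate (EtOH, 70 °C) should give the N-unsubstituted hydrazone F1. Oxidation with activated MnO2 (CH2Cl2, 0 °C) should give a cold solution of diazoalkane 15. Slow addition of this to CuBr (5 mol %) in CH2Cl2 at 0 °C should give 17. This is the long-established copper-halide-catalysed ring expansion of benzene rings by non-stabilised diazoalkanes. The carbene is released at low temperature from a preformed diazo compound, with no base or sulfinate present.

**Step 12.** The cobalt carbenoid may add at C8=C9 or twice. It may approach the wrong face. The zinc halides may ionise the dienylic C2–O bond of 17 or 18.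

Fallback, from 17 back to 18: dibromocarbene (CHBr3, KOt-Bu, pentane, –20 °C) should add to the most accessible alkene to give the gem-dibromocyclopropane F2. Me2CuLi (Et2O, –40 °C) followed by MeI should replace both bromines by methyl and give 18. The whole sequence is basic.

**Step 2.** The silyloxy group next to C4 and the electron-rich ring may slow the conjugate addition. This would allow 1,2-addition at the aryl ester or erode the enantioselectivity.

Fallback, from 2 back to 3: uncatalysed copper-mediated addition (i-BuMgBr, CuI, Me3SiCl, THF, –40 °C) should give the racemic lactone F3. (S)-1-Phenylethylamine (toluene, 60 °C) should open it to two diastereomeric hydroxy amides, and crystallisation or chromatography should give the (S)-configured amide F4. TsOH in toluene at 90 °C should close it back to 3. This is a classical resolution.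

**Step 15.** The second formylation may stall after the first iminium group has deactivated the ring. The hydrogen chloride released may ionise the allylic ether or move the alkene.

Fallback, from 20 directly to 21: magnesium-phenoxide-directed ortho-formylation (MgCl2, Et3N, paraformaldehyde, MeCN, reflux). Each phenol directs formaldehyde to its free ortho position in a basic medium. No new isolated compound arises.

**Step 10.** Exchange at the neopentyl-type hydrazone may be slow or stop at partial hydrolysis.

Fallback, from 13 back to 14: hydrolysis with Cu(OAc)2 in THF/H2O at rt should give the free aldehyde F5. This non-enolisable aldehyde should condense with TsNHNH2 in MeOH at rt to give 14.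

Further compounds

F1 | step 11 | (2R,4R,5S)-5-isobutyl-4-methyl-2-(2-methylphenyl)-6,8-bis(triisopropylsilyloxy)-2,3,4,5-tetrahydro-1-benzoxepine-4-carbaldehyde hydrazone (E) | Cc1ccccc1[C@H]1C[C@@](C)(/C=N/N)[C@H](CC(C)C)c2c(O[Si](C(C)C)(C(C)C)C(C)C)cc(O[Si](C(C)C)(C(C)C)C(C)C)cc2O1
F2 | step 12 | gem-dibromocyclopropane analogue of 18 (CBr2 in place of CMe2 on C6–C7) | CC1=C2[C@H]([C@H]3[C@@H](C=C1)C3(Br)Br)[C@]1(C)C[C@H]2Oc2cc(O[Si](C(C)C)(C(C)C)C(C)C)cc(O[Si](C(C)C)(C(C)C)C(C)C)c2[C@H]1CC(C)C
F3 | step 2 | racemic 4-isobutyl-5,7-bis(triisopropylsilyloxy)chroman-2-one | O=C1CC(CC(C)C)c2c(O[Si](C(C)C)(C(C)C)C(C)C)cc(O[Si](C(C)C)(C(C)C)C(C)C)cc2O1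
F4 | step 2 | (3S)-3-[2-hydroxy-4,6-bis(triisopropylsilyloxy)phenyl]-5-methyl-N-[(1S)-1-phenylethyl]hexanamide | C[C@H](NC(=O)C[C@H](CC(C)C)c1c(O[Si](C(C)C)(C(C)C)C(C)C)cc(O[Si](C(C)C)(C(C)C)C(C)C)cc1O)c1ccccc1
F0 | step 15 | none | none
F5 | step 10 | (2R,4R,5R)-5-isobutyl-4-methyl-2-(2-methylphenyl)-6,8-bis(triisopropylsilyloxy)-2,3,4,5-tetrahydro-1-benzoxepine-4-carbaldehyde | Cc1ccccc1[C@H]1C[C@@](C)(C=O)[C@H](CC(C)C)c2c(O[Si](C(C)C)(C(C)C)C(C)C)cc(O[Si](C(C)C)(C(C)C)C(C)C)cc2O1
A1 | alternative 1 | cyclohexene oxide precursor: epoxide across C4 (methyl) and C7', C2 silyl ether, C10 ketone, cyclopropane on C6–C7 | O=C1[C@@H]2[C@H]([C@H]3[C@@H](CC1)C3(C)C)[C@@]4(C)O[C@H]4C[C@H]2O[Si](C)(C)C(C)(C)C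
A2 | alternative 1 | ring-contracted cyclopentane with quaternary C4 bearing methyl and formyl (C7') | O=C1[C@@H]2[C@H]([C@H]3[C@@H](CC1)C3(C)C)[C@@](C)(C=O)C[C@H]2O[Si](C)(C)C(C)(C)C
A3 | alternative 2 | C2 allylic alcohol carrying the 2-fluoro-3,5-diformyl-4,6-dimethoxyphenyl group on C7' | CC1=C2[C@H]([C@H]3[C@@H](CC1)C3(C)C)[C@](C)(C[C@H]2O)[C@H](CC(C)C)c1c(F)c(C=O)c(OC)c(C=O)c1OC
A4 | alternative 2 | 4',6'-di-O-methyl ether of the target | CC1=C2[C@H]([C@H]3[C@@H](CC1)C3(C)C)[C@]1(C)C[C@H]2Oc2c(C=O)c(OC)c(C=O)c(OC)c2[C@H]1CC(C)C
A5 | alternative 3 | cyclic α-diazoketone (diazo on C1, ketone on C10) joined through C5 to C4 of the 6,8-dimethoxy-2,3,4,5-tetrahydro-1-benzoxepine | O=C1C(=[N+]=[N-])[C@H]([C@H]3[C@@H](CC1)C3(C)C)[C@]1(C)CCOc2cc(OC)cc(OC)c2[C@H]1CC(C)C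
A6 | alternative 3 | bridged C10 ketone (C1 epimerisable) | O=C1C2[C@H]([C@H]3[C@@H](CC1)C3(C)C)[C@]1(C)C[C@H]2Oc2cc(OC)cc(OC)c2[C@H]1CC(C)C
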